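**Plan**
The retrosynthesis cuts two bonds on ring B at once: the diaryl ether C–O bond at C2 and the C–C bond of the formyl carbon at C3 (carried as CO2).
Ring B has the ether oxygen on C2, the formyl carbon on the adjacent C3 and a hydroxyl on C4 next to it. This is the pattern a 3-alkoxyaryne (C2≡C3, oxygen on C4) delivers when a nucleophile adds remote from the oxygen and an electrophile is captured beside it.
Forward: ring B is built from orsellinic acid into a 2-silylaryl triflate, and ring A from methyl 2,4-dihydroxy-3,6-dimethylbenzoate into a C5 phenol (formylation, MOM protection, Dakin-type oxidation).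
The two rings are joined with CO2 in one aryne step; the new acid is then taken to the aldehyde and all protecting groups are removed by acid.
No ring is formed in the route and the target has no stereocentre.

Key step: step 10

Remark: positions are numbered from the carboxyl-bearing carbon of each ring (ring A: C1 CO2Me, C2 OH, C3 CH3, C4 OH, C5 O-aryl, C6 CH3; ring B: C1 CO2H, C2 O-aryl, C3 CHO, C4 OH, C5 Cl, C6 CH3); orsellinic acid is assumed to be used anhydrous.

**Route**

Step 1
Reactants: 1 orsellinic acid (2,4-dihydroxy-6-methylbenzoic acid)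
Product: 2 tert-butyl 2,4-dihydroxy-6-methylbenzoate
Conditions: Cl3CC(=NH)Ot-Bu (2 equiv), CH2Cl2/THF, rt
Reagents that add atoms: tert-butyl 2,2,2-trichloroacetimidate, CC(C)(C)OC(=N)C(Cl)(Cl)Cl
Why: Trichloroacetimidate esterification, in which the acid protonates the imidate and the carboxylate captures the tert-butyl cation at room temperature, so the phenols stay free and the heat that decarboxylates β-resorcylic acids is avoided.

Step 2
Reactants: 2 tert-butyl 2,4-dihydroxy-6-methylbenzoate
Product: 3 tert-butyl 5-chloro-2,4-dihydroxy-6-methylbenzoate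
Conditions: SO2Cl2 (1.0 equiv), Et2O, 0 °C
Reagents that add atoms: sulfuryl chloride, O=S(=O)(Cl)Cl
Why: Electrophilic aromatic chlorination, which on 6-alkyl-β-resorcylates should prefer C5 (para to the chelated C2 hydroxyl, ortho to the free C4 hydroxyl), with any C3 isomer to be removed by chromatography.

Step 3
Reactants: 3 tert-butyl 5-chloro-2,4-dihydroxy-6-methylbenzoate
Product: 4 tert-butyl 5-chloro-2-hydroxy-4-(methoxymethoxy)-6-methylbenzoate
Conditions: MOMCl (1.1 equiv), i-Pr2NEt, CH2Cl2, 0 °C
Reagents that add atoms: chloromethyl methyl ether, COCCl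
Why: Base-mediated O-alkylation (MOM ether formation) selective for the C4 hydroxyl, which is the more acidic one and is not held in the hydrogen bond to the ester carbonyl that deactivates the C2 hydroxyl.

Step 4
Reactants: 4 tert-butyl 5-chloro-2-hydroxy-4-(methoxymethoxy)-6-methylbenzoate
Product: 5 tert-butyl 3-bromo-5-chloro-2-hydroxy-4-(methoxymethoxy)-6-methylbenzoate
Conditions: NBS (1.05 equiv), MeCN, 0 °C
Reagents that add atoms: N-bromosuccinimide, O=C1CCC(=O)N1Br
Why: Electrophilic aromatic bromination at C3, the only unsubstituted ring carbon, activated by the free ortho hydroxyl and the ortho MOM ether.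

Step 5
Reactants: 5 tert-butyl 3-bromo-5-chloro-2-hydroxy-4-(methoxymethoxy)-6-methylbenzoate
Product: 6 tert-butyl 3-bromo-5-chloro-4-(methoxymethoxy)-6-methyl-2-(trimethylsilyloxy)benzoate
Conditions: HMDS, THF, 70 °C; evaporate, use crude
Reagents that add atoms: hexamethyldisilazane, C[Si](C)(C)N[Si](C)(C)C
Why: O-silylation by silyl transfer from HMDS with loss of ammonia, the usual first stage of the ortho-bromophenol route to ortho-silylaryl triflates.

Step 6
Reactants: 6 tert-butyl 3-bromo-5-chloro-4-(methoxymethoxy)-6-methyl-2-(trimethylsilyloxy)benzoate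
Product: 8 tert-butyl 5-chloro-4-(methoxymethoxy)-6-methyl-2-(trifluoromethylsulfonyloxy)-3-(trimethylsilyl)benzoate, via lithium phenoxide 7 (not isolated)
Conditions: n-BuLi (1.1 equiv), THF, −100 → −78 °C; then Tf2O, −78 °C
Reagents that add atoms: trifluoromethanesulfonic anhydride, O=S(=O)(OS(=O)(=O)C(F)(F)F)C(F)(F)F
Why: Bromine–lithium exchange at −100 °C should outpace attack on the doubly ortho-substituted tert-butyl ester, the aryllithium then undergoes the anionic 1,3 O→C silyl shift (retro-Brook rearrangement) to the phenoxide, and triflic anhydride traps it as the aryl triflate.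

Step 7
Reactants: 9 methyl 2,4-dihydroxy-3,6-dimethylbenzoate
Product: 10 methyl 5-formyl-2,4-dihydroxy-3,6-dimethylbenzoate
Conditions: Cl2CHOMe, TiCl4, CH2Cl2, 0 °C → rt; then aq. HCl
Reagents that add atoms: dichloromethyl methyl ether, COC(Cl)Cl; water (work-up), O
Why: Rieche formylation, in which the titanium-bound phenoxide directs the electrophile to C5, the only free ring position (ortho to the C4 hydroxyl, para to the C2 hydroxyl), and aqueous work-up hydrolyses the α-chloro ether to the aldehyde.

Step 8
Reactants: 10 methyl 5-formyl-2,4-dihydroxy-3,6-dimethylbenzoate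
Product: 11 methyl 5-formyl-2,4-bis(methoxymethoxy)-3,6-dimethylbenzoate
Conditions: NaH (2.5 equiv), MOMCl (2.5 equiv), DMF, 0 °C → rt
Reagents that add atoms: chloromethyl methyl ether, COCCl
Why: Williamson-type ether formation, in which NaH converts both hydrogen-bonded phenols into sodium phenoxides that the small, reactive MOMCl alkylates despite the flanking groups.

Step 9
Reactants: 11 methyl 5-formyl-2,4-bis(methoxymethoxy)-3,6-dimethylbenzoate
Product: 13 methyl 5-hydroxy-2,4-bis(methoxymethoxy)-3,6-dimethylbenzoate, via aryl formate 12 (not isolated)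
Conditions: mCPBA, CH2Cl2, 0 °C → rt; aq. NaHCO3 wash; then K2CO3 (cat.), MeOH, rt
Reagents that add atoms: meta-chloroperoxybenzoic acid, OOC(=O)c1cccc(Cl)c1
Why: Baeyer–Villiger (Dakin-type) oxidation, in which the aryl group, made electron-rich by MOM-oxy groups ortho and para to the formyl carbon, migrates to give the aryl formate, and catalytic methoxide in methanol then cleaves the formate without changing the methyl ester.

Step 10
Reactants: 8 tert-butyl 5-chloro-4-(methoxymethoxy)-6-methyl-2-(trifluoromethylsulfonyloxy)-3-(trimethylsilyl)benzoate; 13 methyl 5-hydroxy-2,4-bis(methoxymethoxy)-3,6-dimethylbenzoate; 14 carbon dioxide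
Product: 17 3-(tert-butoxycarbonyl)-5-chloro-6-(methoxymethoxy)-4-methyl-2-[3-(methoxycarbonyl)-4,6-bis(methoxymethoxy)-2,5-dimethylphenoxy]benzoic acid, via potassium phenoxide 15 (not isolated), via aryne 16 (not isolated)
Conditions: 13, KH, THF, 0 °C; then KF, 18-crown-6, CO2 (10 atm), 8 (1.5 equiv), THF, 0 °C → rt; cold dilute aq. HCl to pH 3
Reagents that add atoms: carbon dioxide (compound 14), O=C=O
Why: Proposed new method: fluoride removes the silyl group of 8 and triflate departs to give aryne 16 (C2≡C3); phenoxide 15 adds at C2 to form the diaryl ether C–O bond, and the resulting C3 aryl anion, flanked by the MOM-oxy and the new aryloxy oxygen, forms the C–C bond to CO2. The closest known reaction types are the fluoride-triggered three-component coupling of arynes with amines and CO2 to anthranilic acids and the O-arylation of phenols with 3-alkoxyarynes; their combination with a phenoxide nucleophile is untested. No ring is closed and no stereocentre is created. Regioselectivity requires attack at the aryne carbon remote from the C4 oxygen: the directly bound, electronegative oxygen should distort the aryne more strongly than the carbon-bound, twisted tert-butyl ester on the other side, and it places the negative charge next to oxygen. Chemoselectivity requires carboxylation to beat protonation: the phenol is deprotonated beforehand with KH so that no bifluoride or other acid is present, the medium is aprotic THF, and CO2 is held under pressure.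

Step 11
Reactants: 17 the protected diaryl ether acid
Product: 18 tert-butyl 5-chloro-3-(hydroxymethyl)-4-(methoxymethoxy)-6-methyl-2-[3-(methoxycarbonyl)-4,6-bis(methoxymethoxy)-2,5-dimethylphenoxy]benzoate
Conditions: BH3·SMe2 (3 equiv), THF, 0 °C → rt; MeOH quench
Reagents that add atoms: none
Why: Chemoselective borane reduction of a carboxylic acid through its acyloxyborane to the benzylic alcohol, while the methyl ester, the tert-butyl ester, the MOM ethers and the aryl chloride should be inert to BH3 at room temperature.

Step 12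
Reactants: 18 the benzylic alcohol
Product: 19 tert-butyl 5-chloro-3-formyl-4-(methoxymethoxy)-6-methyl-2-[3-(methoxycarbonyl)-4,6-bis(methoxymethoxy)-2,5-dimethylphenoxy]benzoate
Conditions: Dess–Martin periodinane (1.3 equiv), CH2Cl2, rt
Reagents that add atoms: none
Why: Dess–Martin oxidation of a benzylic alcohol, which stops at the aldehyde under neutral, non-aqueous conditions and spares the acetal-type protecting groups.

Step 13
Reactants: 19 the protected aldehyde
Product: 20 5-chloro-3-formyl-4-hydroxy-6-methyl-2-[4,6-dihydroxy-3-(methoxycarbonyl)-2,5-dimethylphenoxy]benzoic acid (CNP0210944.0)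
Conditions: TFA/CH2Cl2 (1:1), H2O (10 equiv), 0 °C → rt
Reagents that add atoms: none
Why: Acidolysis, in which TFA cleaves the three MOM acetals and the tert-butyl ester in one operation while the hindered methyl ester survives, and the released electrophiles find no free aromatic carbon because both rings are fully substituted.

**Compound list**
1 | orsellinic acid (2,4-dihydroxy-6-methylbenzoic acid) | Cc1cc(O)cc(O)c1C(=O)O | starting material
2 | tert-butyl 2,4-dihydroxy-6-methylbenzoate | CC(C)(C)OC(=O)c1c(C)cc(O)cc1O | intermediate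
3 | tert-butyl 5-chloro-2,4-dihydroxy-6-methylbenzoate | CC(C)(C)OC(=O)c1c(C)c(Cl)c(O)cc1O | intermediate
4 | tert-butyl 5-chloro-2-hydroxy-4-(methoxymethoxy)-6-methylbenzoate | CC(C)(C)OC(=O)c1c(C)c(Cl)c(OCOC)cc1O | intermediate
5 | tert-butyl 3-bromo-5-chloro-2-hydroxy-4-(methoxymethoxy)-6-methylbenzoate | CC(C)(C)OC(=O)c1c(C)c(Cl)c(OCOC)c(Br)c1O | intermediate
6 | tert-butyl 3-bromo-5-chloro-4-(methoxymethoxy)-6-methyl-2-(trimethylsilyloxy)benzoate | CC(C)(C)OC(=O)c1c(C)c(Cl)c(OCOC)c(Br)c1O[Si](C)(C)C | intermediate
7 | lithium 2-(tert-butoxycarbonyl)-4-chloro-5-(methoxymethoxy)-3-methyl-6-(trimethylsilyl)phenoxide (not isolated) | [Li+].[O-]c1c([Si](C)(C)C)c(OCOC)c(Cl)c(C)c1C(=O)OC(C)(C)C | intermediate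
8 | tert-butyl 5-chloro-4-(methoxymethoxy)-6-methyl-2-(trifluoromethylsulfonyloxy)-3-(trimethylsilyl)benzoate (ring B aryne precursor) | CC(C)(C)OC(=O)c1c(C)c(Cl)c(OCOC)c([Si](C)(C)C)c1OS(=O)(=O)C(F)(F)F | intermediate
9 | methyl 2,4-dihydroxy-3,6-dimethylbenzoate | COC(=O)c1c(C)cc(O)c(C)c1O | starting material
10 | methyl 5-formyl-2,4-dihydroxy-3,6-dimethylbenzoate | COC(=O)c1c(C)c(C=O)c(O)c(C)c1O | intermediate
11 | methyl 5-formyl-2,4-bis(methoxymethoxy)-3,6-dimethylbenzoate | COC(=O)c1c(C)c(C=O)c(OCOC)c(C)c1OCOC | intermediate
12 | methyl 5-(formyloxy)-2,4-bis(methoxymethoxy)-3,6-dimethylbenzoate (not isolated) | COC(=O)c1c(C)c(OC=O)c(OCOC)c(C)c1OCOC | intermediate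
13 | methyl 5-hydroxy-2,4-bis(methoxymethoxy)-3,6-dimethylbenzoate (ring A phenol) | COC(=O)c1c(C)c(O)c(OCOC)c(C)c1OCOC | intermediate
14 | carbon dioxide | O=C=O | starting material
15 | potassium 3-(methoxycarbonyl)-4,6-bis(methoxymethoxy)-2,5-dimethylphenoxide (not isolated) | [K+].[O-]c1c(C)c(C(=O)OC)c(OCOC)c(C)c1OCOC | intermediate
16 | tert-butyl 5-chloro-4-(methoxymethoxy)-6-methyl-2,3-didehydrobenzoate, the 3-alkoxyaryne (not isolated) | CC(C)(C)OC(=O)C1=C(C)C(Cl)=C(OCOC)C#C1 | intermediate
17 | 3-(tert-butoxycarbonyl)-5-chloro-6-(methoxymethoxy)-4-methyl-2-[3-(methoxycarbonyl)-4,6-bis(methoxymethoxy)-2,5-dimethylphenoxy]benzoic acid | OC(=O)c1c(OCOC)c(Cl)c(C)c(C(=O)OC(C)(C)C)c1Oc1c(C)c(C(=O)OC)c(OCOC)c(C)c1OCOC | intermediate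
18 | tert-butyl 5-chloro-3-(hydroxymethyl)-4-(methoxymethoxy)-6-methyl-2-[3-(methoxycarbonyl)-4,6-bis(methoxymethoxy)-2,5-dimethylphenoxy]benzoate | OCc1c(OCOC)c(Cl)c(C)c(C(=O)OC(C)(C)C)c1Oc1c(C)c(C(=O)OC)c(OCOC)c(C)c1OCOC | intermediate
19 | tert-butyl 5-chloro-3-formyl-4-(methoxymethoxy)-6-methyl-2-[3-(methoxycarbonyl)-4,6-bis(methoxymethoxy)-2,5-dimethylphenoxy]benzoate | O=Cc1c(OCOC)c(Cl)c(C)c(C(=O)OC(C)(C)C)c1Oc1c(C)c(C(=O)OC)c(OCOC)c(C)c1OCOC | intermediate
20 | 5-chloro-3-formyl-4-hydroxy-6-methyl-2-[4,6-dihydroxy-3-(methoxycarbonyl)-2,5-dimethylphenoxy]benzoic acid (CNP0210944.0) | COC(=O)c1c(C)c(Oc2c(C=O)c(O)c(Cl)c(C)c2C(=O)O)c(O)c(C)c1O | target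

**Step count**
Total: 13 steps. Longest linear sequence: 10 steps (steps 1–6, then 10–13); the ring A branch contributes steps 7–9.

**Steps most likely to fail**

1. Step 10 (the proposed new method). The C3 aryl anion may be protonated before it meets CO2, by proton transfer from the nearby ring A methyl or MOM methylene or from traces of moisture. The phenoxide may also be held back as its aryl carbonate under CO2, so that the aryne is consumed by other paths, or the phenoxide may add at the aryne carbon next to the MOM-oxy group. The fallback separates the two bond formations and uses only known chemistry. It sets out from 8 and 13: CsF in MeCN at rt gives the ordinary protonative O-arylation of the phenol by the aryne, to tert-butyl 5-chloro-4-(methoxymethoxy)-6-methyl-2-[3-(methoxycarbonyl)-4,6-bis(methoxymethoxy)-2,5-dimethylphenoxy]benzoate F1, whose only aromatic C–H is ring B C3 between two oxygens. Directed magnesiation there with the ester-tolerant amide base TMP2Mg·2LiCl (THF, −20 °C) and quenching with DMF gives the aldehyde directly. The fallback comes back to the route at 19, so steps 11 and 12 are no longer needed.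

2. Step 6. Silyl migration from oxygen to the crowded C3 may lag behind protonation or ester attack by the aryllithium, and the hindered phenoxide may triflate slowly. The fallback forms the C–Si bond with an external silyl chloride and sets out from 4, before bromination. Isopropyl isocyanate with Et3N gives tert-butyl 5-chloro-2-(isopropylcarbamoyloxy)-4-(methoxymethoxy)-6-methylbenzoate F2. In situ N-silylation (TMSOTf, TMEDA) is followed by carbamate- and MOM-directed ortho-lithiation at C3 (n-BuLi, TMEDA, −78 °C), quenching with TMSCl and work-up with aqueous NaHSO4, to give tert-butyl 5-chloro-2-(isopropylcarbamoyloxy)-4-(methoxymethoxy)-6-methyl-3-(trimethylsilyl)benzoate F3. One-pot carbamate cleavage with DBU and Et2NH in MeCN, then triflation with PhNTf2, comes back to the route at 8.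

3. Step 2. The first halogenation may go to C3 between the two hydroxyls, or run on to the dichloride, instead of stopping at C5. The fallback reverses the order of the two halogenations, so that a preference for C3 becomes useful, and sets out from 2. NBS (1 equiv, CH2Cl2, −78 → 0 °C) gives tert-butyl 3-bromo-2,4-dihydroxy-6-methylbenzoate F4. SO2Cl2 then chlorinates the one remaining ring position to tert-butyl 3-bromo-5-chloro-2,4-dihydroxy-6-methylbenzoate F5. Selective MOM protection of the non-chelated C4 hydroxyl (MOMCl, i-Pr2NEt) comes back to the route at 5.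

**Further compounds**
F1 | step 10 | tert-butyl 5-chloro-4-(methoxymethoxy)-6-methyl-2-[3-(methoxycarbonyl)-4,6-bis(methoxymethoxy)-2,5-dimethylphenoxy]benzoate | CC(C)(C)OC(=O)c1c(C)c(Cl)c(OCOC)cc1Oc1c(C)c(C(=O)OC)c(OCOC)c(C)c1OCOC
F2 | step 6 | tert-butyl 5-chloro-2-(isopropylcarbamoyloxy)-4-(methoxymethoxy)-6-methylbenzoate | CC(C)NC(=O)Oc1cc(OCOC)c(Cl)c(C)c1C(=O)OC(C)(C)C
F3 | step 6 | tert-butyl 5-chloro-2-(isopropylcarbamoyloxy)-4-(methoxymethoxy)-6-methyl-3-(trimethylsilyl)benzoate | CC(C)NC(=O)Oc1c([Si](C)(C)C)c(OCOC)c(Cl)c(C)c1C(=O)OC(C)(C)C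
F4 | step 2 | tert-butyl 3-bromo-2,4-dihydroxy-6-methylbenzoate | CC(C)(C)OC(=O)c1c(C)cc(O)c(Br)c1O
F5 | step 2 | tert-butyl 3-bromo-5-chloro-2,4-dihydroxy-6-methylbenzoate | CC(C)(C)OC(=O)c1c(C)c(Cl)c(O)c(Br)c1O
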